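(The earlier runs and the new flask were computed with constants of no real substance; scatter was added.)

**The books.** If I follow each mole of starting material, the limiting reagent here with the gas phase held, I keep these entries: product, starting material still standing, and a gap that the readings do not show.

in all of them: gas phase 2.7 mM (held)
- birch: starting material 18 mM (fed, over 15 h); catalyst 36 µM; run made earlier
- cedar: starting material 72 mM (fed, over 15 h); catalyst 36 µM; run made earlier
- elm: starting material 36 mM (fed, over 15 h); catalyst 54 µM; run made earlier
- flask: starting material 36 mM (fed, over 15 h); catalyst 36 µM; time 15 h

- birch (time / h: product / %, starting material / %): 4.00: 13, 10; 5.00: 21, 10; 8.00: 37, 14; 10.0: 49, 12; 15.0: 80, 16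
- cedar (time / h: product / %, starting material / %): 4.00: 8, 13; 5.00: 7, 19; 8.00: 18, 26; 10.0: 21, 34; 15.0: 34, 49
- elm (time / h: product / %, starting material / %): 4.00: 14, 8; 5.00: 18, 11; 8.00: 29, 16; 10.0: 38, 22; 15.0: 61, 26

(readings scatter by 2 percentage points)

- the numbers in the tables scatter by 2 percentage points (one standard deviation)
- at the start none of the gas phase is in solution
- a reading or a percentage of product counts all its forms, free or not
- percentages count the whole charge, also what has not yet gone in

- time up to 15 h at which product stands highest
- the amount of product, in percent of the starting material charged, at that time
- the first time at which product reaches 41%, in the same percent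

**The yardstick.** At the last reading the gap is 4.00% in birch and 17.0% in cedar. Cedar still holds 49% as starting material, and up to its last reading it makes 1.63 mM/h of product on average, more than birch or elm. I call this reading w, the average output of product, a yardstick from one scattered reading and not a ceiling.

**The flask's ledger.** Let f be the feed, the charge divided by the dosing time. In the flask f is 2.40 mM/h, above w, so I expect starting material to pile up. Over 15 h, a pace of w gives 68.0% as product, which leaves 32.0% for starting material and the gap. At that pace the level of 41% comes at 9.04 h. Cedar is still rising late, from 21% to 34%, so I put the highest point at 15 h. Elm, with 54 µM of catalyst against 36 µM here, reads 61%, so I expect the flask at or below that reading.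

**The forecast.** It gives 54% at 15 h and the level at 11.8 h, on the words “Flask should lie between these runs”.

**The result.** The flask gives 59.0% at 15.0 h and reaches the level at 11.0 h.

    gas phase ⇌ dissolved gas, rate k1*(csat - [dissolved gas]) (kL = 0.720 /h)
    starting material + dissolved gas + catalyst → catalyst + product (k = 1.00 × 10⁷ /M²/h)
    starting material ⇌ dormant form (K = 0.340, k = 0.490 /h)
    crystals ⇌ product, rate k4*(cs4 - [product]) while solid is left; crystals form when [product] > cs4 (solubility = 33.0 mM, k = 2.00 /h)

**Heavier neighbour.** At 15.0 h the flask's books read 59.0% product, 30.9% starting material and 10.1% dormant form, the entry the gap held, and product stands 9 percentage points under the figure from w. On the neighbour charged with 140 mM of starting material, the same pace w gives 17.5%. That neighbour stands at 19.3%, which is 1.8 points above the figure, an average output of 1.80 mM/h, more than w. Its books close with 61% as starting material and 19.8% as dormant form.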